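**Retrosynthetic overview**
- The ten-membered carbocycle is closed last, by ring-closing metathesis at C3=C4 (the citronellyl alkene plus a 2-substituted acrylate, losing 2-methylpropene); the angelate goes on just before, with inversion at C6.
- Key disconnection: the exocyclic C6–C7 bond. A 3-(bromomethyl)butenolide is reduced by zinc to a species nucleophilic at the butenolide β-carbon (a lactone homoenolate equivalent), which adds to a C6 aldehyde. This sets C6 and C7 and unveils the α-methylene lactone.
- The butenolide bromide comes from an α-methylene-γ-butyrolactone, made from (S)-citronellol by enantioselective iridium-catalysed 2-(methoxycarbonyl)allylation (sets C8; C10 comes from the chiral pool).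
- The C4–C6 aldehyde comes from methyl 2-(bromomethyl)acrylate and formaldehyde.
- Ring order: γ-lactone first, carbocycle second.

Assumption: atom labels C1–C15 are the germacranolide numbers of the target (lactone oxygen on C8, angelate on C6, ring-fusion carbon C7, methyl on C10, ester carbon on C4, lactone carbonyl C12, exocyclic methylene C13).
Assumption: both antipodes of the TMBTP ligand are available; step 1 uses the one that gives Si-face addition (5R lactone).

**Step 1**
Reactants: 1 (S)-citronellol; 2 methyl 2-(acetoxymethyl)prop-2-enoate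
Product: 5 (5R)-5-[(2S)-2,6-dimethylhept-5-en-1-yl]-3-methylideneoxolan-2-one, via (S)-citronellal 3 (not isolated), via hydroxy ester 4 (not isolated)
Conditions: [Ir(cod)Cl]2 (2.5 mol %), TMBTP (5 mol %), 4-cyano-3-nitrobenzoic acid (10 mol %), Cs2CO3 (20 mol %), THF, 70 °C; then p-TsOH·H2O (5 mol %), CH2Cl2, 23 °C
Reagents that add atoms: none
Why: Iridium-catalysed transfer-hydrogenative carbonyl 2-(alkoxycarbonyl)allylation (Krische-type coupling from the alcohol oxidation level): the catalyst dehydrogenates 1 to aldehyde 3, ionises 2 to a nucleophilic π-allyl iridium species and adds it to the Si face of 3 under ligand control (C8 = R; the remote C10 methyl is a spectator), and γ-hydroxy ester 4 lactonises with loss of methanol.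

**Step 2**
Reactants: 5 (5R)-5-[(2S)-2,6-dimethylhept-5-en-1-yl]-3-methylideneoxolan-2-one
Product: 7 (5R)-3-(bromomethyl)-5-[(2S)-5,6-dibromo-2,6-dimethylheptyl]furan-2(5H)-one (both epimers at the side-chain CHBr), via tetrabromide 6 (not isolated)
Conditions: Br2 (2.05 equiv), CH2Cl2, −78 → 23 °C; then Et3N (1.2 equiv), 0 °C, 30 min
Reagents that add atoms: bromine, BrBr
Why: Electrophilic bromine addition to both alkenes (the trisubstituted side-chain alkene is thereby parked as a vicinal dibromide), then E2 dehydrobromination of the carbonyl-activated tertiary α-bromo lactone toward the ring CH2, which gives the conjugated endocyclic butenolide carrying the allylic CH2Br; C8 and C10 are untouched and the new CHBr centre is erased in step 5.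

**Step 3**
Reactants: 8 methyl 2-(bromomethyl)prop-2-enoate; 9 formaldehyde (37% aqueous)
Product: 11 methyl 4-hydroxy-2-methylidenebutanoate, via allylzinc bromide 10 (not isolated)
Conditions: Zn dust (1.5 equiv), THF/sat. aq NH4Cl (1:1), 0 → 23 °C
Reagents that add atoms: none
Why: Zinc Barbier allylation of formaldehyde by the 2-(methoxycarbonyl)allyl zinc reagent; the buffered aqueous medium protonates the alkoxide at once, so the γ-hydroxy ester is isolated open-chain.

**Step 4**
Reactants: 11 methyl 4-hydroxy-2-methylidenebutanoate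
Product: 12 methyl 2-methylidene-4-oxobutanoate
Conditions: Dess–Martin periodinane (1.2 equiv), CH2Cl2, 0 °C, 1 h; used crude at once
Reagents that add atoms: none
Why: Dess–Martin oxidation at 0 °C gives the β,γ-unsaturated aldehyde before it can slip into conjugation.

**Step 5** (key step)
Reactants: 7 (5R)-3-(bromomethyl)-5-[(2S)-5,6-dibromo-2,6-dimethylheptyl]furan-2(5H)-one; 12 methyl 2-methylidene-4-oxobutanoate
Product: 14 methyl (4S)-4-[(2R,3R)-2-[(2S)-2,6-dimethylhept-5-en-1-yl]-4-methylidene-5-oxooxolan-3-yl]-4-hydroxy-2-methylidenebutanoate, via butenolide allylzinc bromide 13 (not isolated)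
Conditions: Zn dust (6 equiv), 12 (3 equiv), THF/sat. aq NH4Cl (2:1), 0 → 23 °C
Reagents that add atoms: none
Why: Zinc Barbier (vinylogous Reformatsky-type) allylation, the polarity-reversed C6–C7 bond formation: zinc strips the vicinal dibromide back to the trisubstituted alkene and inserts into the allylic C–Br bond, which turns the normally electrophilic β-carbon C7 of the butenolide into a nucleophile (lactone homoenolate equivalent 13) that attacks the aldehyde carbon of 12 in an SE2′ sense through a six-membered chair transition state, on the face anti to the C8 side chain (C7 trans to C8) and with the aldehyde substituent equatorial on the ring-locked E-type allyl unit (anti adduct, C6 = S, the epimer that step 6 inverts), while the double-bond shift unveils the α-methylene lactone and NH4Cl protonates the zinc alkoxide before it can lactonise or translactonise.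

**Step 6**
Reactants: 14 methyl (4S)-4-[(2R,3R)-2-[(2S)-2,6-dimethylhept-5-en-1-yl]-4-methylidene-5-oxooxolan-3-yl]-4-hydroxy-2-methylidenebutanoate; 15 angelic acid
Product: 16 methyl (4R)-4-[(2R,3S)-2-[(2S)-2,6-dimethylhept-5-en-1-yl]-4-methylidene-5-oxooxolan-3-yl]-2-methylidene-4-{[(2Z)-2-methylbut-2-enoyl]oxy}butanoate
Conditions: PPh3 (2.5 equiv), DIAD (2.5 equiv), toluene, 0 °C (betaine pre-formed); then 14 and 15 (2.5 equiv), 0 → 23 °C
Reagents that add atoms: none
Why: Mitsunobu esterification: SN2 displacement of the alkoxyphosphonium of 14 by angelate inverts C6 to the required R configuration under neutral conditions that neither isomerise the Z-angelate to tiglate nor trigger lactonisation, and pre-forming the betaine keeps free PPh3 away from the two acrylate units.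

**Step 7**
Reactants: 16 methyl (4R)-4-[(2R,3S)-2-[(2S)-2,6-dimethylhept-5-en-1-yl]-4-methylidene-5-oxooxolan-3-yl]-2-methylidene-4-{[(2Z)-2-methylbut-2-enoyl]oxy}butanoate
Product: 17 methyl (3aS,4R,6E,10S,11aR)-10-methyl-3-methylidene-4-{[(2Z)-2-methylbut-2-enoyl]oxy}-2-oxo-2,3,3a,4,5,8,9,10,11,11a-decahydrocyclodeca[b]furan-6-carboxylate (CNP0510087.1)
Conditions: second-generation Hoveyda–Grubbs catalyst (15 mol %), toluene (1 mM), 90 °C, Ar sparge
Reagents that add atoms: none
Why: Ring-closing metathesis: the ruthenium alkylidene generated at C3 from the trisubstituted alkene (loss of 2-methylpropene) closes onto the 2-substituted acrylate to give the ten-membered ring, whose preferred ring-cis geometry is also the conjugated E (tiglate-type) enoate with C2 trans to CO2Me; no stereocentre is touched.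

**Compound list**
1 | (S)-citronellol, (3S)-3,7-dimethyloct-6-en-1-ol | C[C@@H](CCC=C(C)C)CCO | starting material
2 | methyl 2-(acetoxymethyl)prop-2-enoate | C=C(COC(C)=O)C(=O)OC | starting material
3 | (S)-citronellal, (3S)-3,7-dimethyloct-6-enal | C[C@@H](CCC=C(C)C)CC=O | intermediate
4 | methyl (4R,6S)-4-hydroxy-6,10-dimethyl-2-methylideneundec-9-enoate | C=C(C[C@H](O)C[C@@H](C)CCC=C(C)C)C(=O)OC | intermediate
5 | (5R)-5-[(2S)-2,6-dimethylhept-5-en-1-yl]-3-methylideneoxolan-2-one | C=C1C(=O)O[C@H](C[C@@H](C)CCC=C(C)C)C1 | intermediate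
6 | (5R)-3-bromo-3-(bromomethyl)-5-[(2S)-5,6-dibromo-2,6-dimethylheptyl]oxolan-2-one (epimers at ring C3 and at the side-chain CHBr) | BrCC1(Br)C(=O)O[C@H](C[C@@H](C)CCC(Br)C(C)(C)Br)C1 | intermediate
7 | (5R)-3-(bromomethyl)-5-[(2S)-5,6-dibromo-2,6-dimethylheptyl]furan-2(5H)-one (epimers at the side-chain CHBr) | O=C1O[C@H](C[C@@H](C)CCC(Br)C(C)(C)Br)C=C1CBr | intermediate
8 | methyl 2-(bromomethyl)prop-2-enoate | C=C(CBr)C(=O)OC | starting material
9 | formaldehyde | C=O | starting material
10 | [2-(methoxycarbonyl)prop-2-en-1-yl]zinc bromide | C=C(C[Zn]Br)C(=O)OC | intermediate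
11 | methyl 4-hydroxy-2-methylidenebutanoate | C=C(CCO)C(=O)OC | intermediate
12 | methyl 2-methylidene-4-oxobutanoate | C=C(CC=O)C(=O)OC | intermediate
13 | {[(5R)-5-[(2S)-2,6-dimethylhept-5-en-1-yl]-2-oxo-2,5-dihydrofuran-3-yl]methyl}zinc bromide | O=C1O[C@H](C[C@@H](C)CCC=C(C)C)C=C1C[Zn]Br | intermediate
14 | methyl (4S)-4-[(2R,3R)-2-[(2S)-2,6-dimethylhept-5-en-1-yl]-4-methylidene-5-oxooxolan-3-yl]-4-hydroxy-2-methylidenebutanoate | C=C1C(=O)O[C@H](C[C@@H](C)CCC=C(C)C)[C@H]1[C@@H](O)CC(=C)C(=O)OC | intermediate
15 | angelic acid, (2Z)-2-methylbut-2-enoic acid | C/C=C(/C)C(=O)O | starting material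
16 | methyl (4R)-4-[(2R,3S)-2-[(2S)-2,6-dimethylhept-5-en-1-yl]-4-methylidene-5-oxooxolan-3-yl]-2-methylidene-4-{[(2Z)-2-methylbut-2-enoyl]oxy}butanoate | C=C1C(=O)O[C@H](C[C@@H](C)CCC=C(C)C)[C@H]1[C@H](OC(=O)/C(C)=C\C)CC(=C)C(=O)OC | intermediate
17 | methyl (3aS,4R,6E,10S,11aR)-10-methyl-3-methylidene-4-{[(2Z)-2-methylbut-2-enoyl]oxy}-2-oxo-2,3,3a,4,5,8,9,10,11,11a-decahydrocyclodeca[b]furan-6-carboxylate | C=C1C(=O)O[C@@H]2C[C@@H](C)CC/C=C(/C(=O)OC)C[C@@H](OC(=O)/C(C)=C\C)[C@@H]12 | target

**Step count and risks**
Total step count: 7. Longest linear sequence: 5 steps (1, 2, 5, 6, 7); the branch 3, 4 joins at step 5.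

The three steps most likely to fail:

Step 7 (ring-closing metathesis). The carbene formed at C3 may close onto the more reactive lactone methylene C13 (eight-membered ring) or oligomerise, and initiation at a trisubstituted alkene is slow. The fallback sets out from 16 and comes back at 17. The lactone methylene is masked by conjugate addition of dimethylamine (Me2NH, THF, 0 °C; the 2-substituted acrylate and the angelate do not react), giving methyl (4R)-4-[(2R,3S)-4-[(dimethylamino)methyl]-2-[(2S)-2,6-dimethylhept-5-en-1-yl]-5-oxooxolan-3-yl]-2-methylidene-4-{[(2Z)-2-methylbut-2-enoyl]oxy}butanoate F1. Its camphorsulfonate salt is cyclised with the same catalyst, now with only one acrylate partner available, to methyl (3aS,4R,6E,10S,11aR)-3-[(dimethylamino)methyl]-10-methyl-4-{[(2Z)-2-methylbut-2-enoyl]oxy}-2-oxo-2,3,3a,4,5,8,9,10,11,11a-decahydrocyclodeca[b]furan-6-carboxylate F2. Methylation with MeI gives {[(3aS,4R,6E,10S,11aR)-6-(methoxycarbonyl)-10-methyl-4-{[(2Z)-2-methylbut-2-enoyl]oxy}-2-oxo-2,3,3a,4,5,8,9,10,11,11a-decahydrocyclodeca[b]furan-3-yl]methyl}trimethylammonium iodide F3, and NaHCO3 then eliminates trimethylamine to restore the α-methylene lactone of 17.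

Step 5 (zinc addition). The sense at C6 rests on a closed chair transition state; an open or zinc-chelated transition state in the aqueous medium would give the C6 epimer, and the product alcohol can lactonise. The fallback sets out from 7 (with 12) and comes back at 16. If the addition delivers mainly methyl (4R)-4-[(2R,3R)-2-[(2S)-2,6-dimethylhept-5-en-1-yl]-4-methylidene-5-oxooxolan-3-yl]-4-hydroxy-2-methylidenebutanoate F4, C6 already has the target configuration and no inversion is used. F4 is acylated with retention by the Yamaguchi mixed anhydride of 15 (2,4,6-trichlorobenzoyl chloride, Et3N, toluene; then F4, DMAP, 23 °C) to give 16.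

Step 2 (bromination and elimination). The E2 step may instead remove a hydrogen of the CH2Br group (giving the exocyclic vinyl bromide) or attack the side-chain dibromide. The fallback sets out from 5 and comes back at 7. One equivalent of Br2 at −78 °C adds only to the electron-rich trisubstituted alkene, giving (5R)-5-[(2S)-5,6-dibromo-2,6-dimethylheptyl]-3-methylideneoxolan-2-one F5. Wohl–Ziegler bromination (NBS, AIBN, PhCF3, 80 °C, stopped near 70% conversion) then abstracts the allylic ring hydrogen of the α-methylene lactone and delivers bromine to the exocyclic terminus with allylic transposition, giving 7 without a base-mediated elimination.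

**Further compounds**
F1 | step 7 | methyl (4R)-4-[(2R,3S)-4-[(dimethylamino)methyl]-2-[(2S)-2,6-dimethylhept-5-en-1-yl]-5-oxooxolan-3-yl]-2-methylidene-4-{[(2Z)-2-methylbut-2-enoyl]oxy}butanoate (epimers at oxolane C4) | CN(C)CC1C(=O)O[C@H](C[C@@H](C)CCC=C(C)C)[C@H]1[C@H](OC(=O)/C(C)=C\C)CC(=C)C(=O)OC
F2 | step 7 | methyl (3aS,4R,6E,10S,11aR)-3-[(dimethylamino)methyl]-10-methyl-4-{[(2Z)-2-methylbut-2-enoyl]oxy}-2-oxo-2,3,3a,4,5,8,9,10,11,11a-decahydrocyclodeca[b]furan-6-carboxylate (epimers at C3) | CN(C)CC1C(=O)O[C@@H]2C[C@@H](C)CC/C=C(/C(=O)OC)C[C@@H](OC(=O)/C(C)=C\C)[C@@H]12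
F3 | step 7 | {[(3aS,4R,6E,10S,11aR)-6-(methoxycarbonyl)-10-methyl-4-{[(2Z)-2-methylbut-2-enoyl]oxy}-2-oxo-2,3,3a,4,5,8,9,10,11,11a-decahydrocyclodeca[b]furan-3-yl]methyl}trimethylammonium iodide (epimers at C3) | C[N+](C)(C)CC1C(=O)O[C@@H]2C[C@@H](C)CC/C=C(/C(=O)OC)C[C@@H](OC(=O)/C(C)=C\C)[C@@H]12.[I-]
F4 | step 5 | methyl (4R)-4-[(2R,3R)-2-[(2S)-2,6-dimethylhept-5-en-1-yl]-4-methylidene-5-oxooxolan-3-yl]-4-hydroxy-2-methylidenebutanoate | C=C1C(=O)O[C@H](C[C@@H](C)CCC=C(C)C)[C@H]1[C@H](O)CC(=C)C(=O)OC
F5 | step 2 | (5R)-5-[(2S)-5,6-dibromo-2,6-dimethylheptyl]-3-methylideneoxolan-2-one (epimers at the side-chain CHBr) | C=C1C(=O)O[C@H](C[C@@H](C)CCC(Br)C(C)(C)Br)C1
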